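Per hour was the unit chosen at the meeting on this flask, in which substrate either goes straight to product or passes into intermediate A, which can return or decompose.

substrate 0.49 M; gas 57 mM (held); time 8.0 d

    coupling partner + intermediate A ⇌ intermediate B (K1 = 11 M⁻¹, k1 = 0.46 M⁻¹ h⁻¹)
    gas ⇌ coupling partner, rate k2*(csat - [coupling partner]) (k2 = 1.2 h⁻¹, csat = 57 mM)
    substrate → product (k3 = 0.063 h⁻¹)
    substrate ⇌ intermediate A (K4 = 0.45, k4 = 0.044 h⁻¹)
    intermediate A → decomposed reagent (k5 = 0.055 h⁻¹)

- product at 8.0 d, in percent of the substrate charged
- the change that raises the amount of product at 8.0 d, in percent of the substrate charged most ("none" if none brings more than 2 percentage points) (violet / green / none)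
- amount of product at 8.0 d, in percent of the substrate charged, after violet

- at the start none of coupling partner is dissolved
- run time (flask): 8.0 d

- violet: doubling the saturation concentration of gas, all else as stated
- green: doubling the transfer coefficient of step 2, all else as stated

I argued that the final yield is a tally of exits. Substrate leaves for product with 0.063 h⁻¹ and enters intermediate A with 0.044 h⁻¹. Product formed per entry into intermediate A is therefore the ratio of these two, and its logarithm, in powers of ten, is 0.156.

Intermediate A returns with 0.0978 h⁻¹ and decomposes with 0.055 h⁻¹. One decomposition therefore takes 2.78 entries, with logarithm 0.444.

The logarithms add to 0.600. I named the result the split, ρ: product formed per unit of decomposed reagent over a finished run, a selectivity factor, 3.98. The yield is then ρ/(1+ρ), or 79.9 %.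

Intermediate B has no exit of its own in the equations, and ρ holds neither the saturation concentration nor the transfer coefficient. Violet doubles the saturation concentration and green doubles the transfer coefficient. I therefore committed to 79.9 % after violet as well, and to no useful change from either.

I also checked the clock. Intermediate B releases with a half-life of 0.691 d, and the run lasts 11.6 of those, so I expected a finished run.

The forecaster replied that “the final split is set by the substrate → product route against decomposition through intermediate A”. The forecast put product at 79.6 %, 79.2 % after violet, with best change none. My figure stood 0.30 percentage points higher, and I kept one figure for both cases.

The flask gave 79.9 %, and 79.8 % after violet, with best change none: violet moved product by −0.1 points and green by 0 points. Read earlier, this flask parts from the forecast's figure: its product has moved by 5 points at 2.04 d. The split of 3.98 carries no substrate concentration, so it gives the same 79.9 % for the neighbouring flask charged with 0.29 M of substrate, and that flask read 79.9 %.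

The numbers were drawn at random within sensible limits.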